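**Retrosynthetic overview**

1. Target 20 comes from bis-silyl ether 19 by fluoride deprotection. The route rests on ring C: its ipso carbon (bonded to C-1) sits between two OMe-bearing carbons and para to the styryl-bearing carbon. The ipso carbon, one C–OMe, one CH and the styryl carbon are C-3, C-4, C-5 and C-6 of a 2-pyrone; the remaining CH and C–OMe come from 1,1-dimethoxyethene.
2. Key disconnection: ring C ⇒ 3-alkyl-4-methoxy-6-styryl-2-pyrone 15 + ketene acetal 16, by [4+2] across C-3/C-6 (new bonds C-6–CH and C-3–C(OMe)), then loss of CO2 and MeOH.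
3. Pyrone 15 ⇒ 6-methylpyrone 11 + aldehyde 12 (vinylogous aldol, dehydration). Pyrone 11 ⇒ lactol 4 + ring-B Grignard reagent 7 (addition, ionic deoxygenation, O-methylation).
4. The C-1 stereocentre ⇒ iminium-catalysed Michael addition of 4-hydroxy-6-methyl-2-pyrone 1 (through C-3) to 4-methoxycinnamaldehyde 2.
5. Ring order: rings A, B, D and the pyrone ring are bought; ring C is the only ring built, last, on the pyrone frame.

Key step: step 8

Remark on the chemistry: ring A is the 4-methoxyphenyl group on C-1, ring B the 4-hydroxy-2-methoxyphenyl group, ring C the 2,6-dimethoxy-4-styrylphenyl group, ring D the 4-hydroxyphenyl group of the styryl unit. The two phenols are carried as silyl ethers (triisopropylsilyl on ring B, tert-butyldimethylsilyl on ring D) because step 4 is run in acid. 4-(tert-Butyldimethylsilyloxy)benzaldehyde 12 is assumed to be commercially available.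

**Step 1**
Reactants: 1 4-hydroxy-6-methyl-2H-pyran-2-one; 2 (E)-4-methoxycinnamaldehyde
Product: 4 (4S)-2-hydroxy-4-(4-methoxyphenyl)-7-methyl-3,4-dihydro-2H,5H-pyrano[4,3-b]pyran-5-one (both anomers), via open-chain Michael aldehyde 3 (not isolated)
Conditions: (S)-2-[diphenyl(trimethylsilyloxy)methyl]pyrrolidine (20 mol %), CH2Cl2, 0 → 25 °C
Reagents that add atoms: none
Why: Iminium-catalysed asymmetric Michael addition followed by hemiacetalisation, a known cascade for 4-hydroxypyrones and enals, in which C-3 of the pyrone adds to the β-carbon of the E,s-trans iminium ion on the face not shielded by the CPh2(OSiMe3) group of the (S)-catalyst, which should set C-1 as (S), and ring closure by the pyrone 4-OH traps the aldehyde and suppresses retro-Michael erosion.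

**Step 2**
Reactants: 5 4-bromo-3-methoxyphenol
Product: 6 (4-bromo-3-methoxyphenoxy)triisopropylsilane
Conditions: iPr3SiCl, imidazole, DMF, 25 °C
Reagents that add atoms: triisopropylsilyl chloride, CC(C)[Si](Cl)(C(C)C)C(C)C
Why: Standard O-silylation of a phenol gives an aryl triisopropylsilyl ether that tolerates Grignard formation, trifluoroacetic acid, carbonate base and heat.

**Step 3**
Reactants: 4 lactol from step 1; 6 (4-bromo-3-methoxyphenoxy)triisopropylsilane (3.3 equiv)
Product: 9 4-hydroxy-3-{(1S)-3-hydroxy-1-(4-methoxyphenyl)-3-[2-methoxy-4-(triisopropylsilyloxy)phenyl]propyl}-6-methyl-2H-pyran-2-one (both carbinol epimers), via arylmagnesium bromide 7 (not isolated), via bromomagnesium pyronolate aldehyde 8 (not isolated)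
Conditions: 6, Mg, I2 (cat.), THF, 50 °C; then 4, THF, 0 → 25 °C; aq. NH4Cl
Reagents that add atoms: none
Why: Grignard addition to a lactol, in which the first equivalent of 7 deprotonates the hemiacetal of 4, which opens to the bromomagnesium 4-pyronolate 8 with a free aldehyde and an unreactive anionic pyrone ring, and a further equivalent of 7 adds to that aldehyde; the new carbinol centre is formed without control and is removed in step 4.

**Step 4**
Reactants: 9 benzylic alcohol from step 3
Product: 10 4-hydroxy-3-{(1S)-1-(4-methoxyphenyl)-3-[2-methoxy-4-(triisopropylsilyloxy)phenyl]propyl}-6-methyl-2H-pyran-2-one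
Conditions: Et3SiH (5 equiv), CF3CO2H (10 equiv), CH2Cl2, −20 → 0 °C
Reagents that add atoms: none
Why: Ionic hydrogenation, in which the alcohol ionises to a benzylic cation stabilised by the ortho-methoxy and para-silyloxy groups of ring B and is reduced by hydride transfer from the silane; a cyclic ether formed by reversible capture of the cation by a pyrone oxygen should re-ionise and be reduced as well, and C-1 is not involved.

**Step 5**
Reactants: 10 4-hydroxypyrone from step 4
Product: 11 4-methoxy-3-{(1S)-1-(4-methoxyphenyl)-3-[2-methoxy-4-(triisopropylsilyloxy)phenyl]propyl}-6-methyl-2H-pyran-2-one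
Conditions: Me2SO4 (1.5 equiv), K2CO3, acetone, 50 °C
Reagents that add atoms: dimethyl sulfate, COS(=O)(=O)OC
Why: O-Alkylation of the acidic vinylogous acid with a hard methylating agent under carbonate conditions, which should favour the 4-methoxy-2-pyrone over the 2-methoxy-4-pyrone isomer and leaves the aryl silyl ether and the non-acidic C-1 hydrogen alone.

**Step 6**
Reactants: 11 6-methylpyrone from step 5; 12 4-(tert-butyldimethylsilyloxy)benzaldehyde
Product: 13 6-{2-[4-(tert-butyldimethylsilyloxy)phenyl]-2-hydroxyethyl}-4-methoxy-3-{(1S)-1-(4-methoxyphenyl)-3-[2-methoxy-4-(triisopropylsilyloxy)phenyl]propyl}-2H-pyran-2-one (both carbinol epimers)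
Conditions: LiN(iPr)2 (1.2 equiv), THF, −78 °C; then 12, −78 °C; AcOH quench at −78 °C
Reagents that add atoms: none
Why: Vinylogous aldol addition, in which the 6-methyl group is the only C–H conjugated to the lactone carbonyl (C-3 is blocked) and its dienolate adds to the non-enolisable aldehyde; the new carbinol centre is uncontrolled and is removed in step 7.

**Step 7**
Reactants: 13 aldol adduct from step 6
Product: 15 6-{(E)-2-[4-(tert-butyldimethylsilyloxy)phenyl]ethenyl}-4-methoxy-3-{(1S)-1-(4-methoxyphenyl)-3-[2-methoxy-4-(triisopropylsilyloxy)phenyl]propyl}-2H-pyran-2-one, via benzylic mesylate 14 (not isolated)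
Conditions: MsCl (1.5 equiv), Et3N (5 equiv), CH2Cl2, 0 → 25 °C
Reagents that add atoms: none
Why: Mesylation followed by base-induced β-elimination across the acidic pyrone-CH2 and the activated benzylic carbon should give the fully conjugated styrylpyrone as the more stable E-alkene.

**Step 8**
Reactants: 15 styrylpyrone from step 7; 16 1,1-dimethoxyethene (20 equiv)
Product: 19 tert-butyl{4-[(E)-2-(3,5-dimethoxy-4-{(1S)-1-(4-methoxyphenyl)-3-[2-methoxy-4-(triisopropylsilyloxy)phenyl]propyl}phenyl)ethenyl]phenoxy}dimethylsilane, via bridged lactone cycloadduct 17 (not isolated), via dimethoxycyclohexadiene 18 (not isolated)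
Conditions: 16 (20 equiv), Et3N (cat.), BHT (cat.), PhMe, sealed tube, 160 °C
Reagents that add atoms: none
Why: The pyrone acts as the 4π component of an inverse-electron-demand [4+2] cycloaddition in which the nucleophilic CH2 of the ketene acetal bonds to the electrophilic C-6 (the δ-carbon of the dienyl lactone) and the acetal carbon to C-3, giving bridged lactone 17, which loses CO2 by retro-[4+2] to diene 18 and then methanol by 1,2-elimination to the arene. The closest known reaction type is the benzannulation of 2-pyrones with 1,1-dimethoxyethene to aryl methyl ethers, established for the pyrone class but fastest with acceptor-substituted pyrones, so a large excess of acetal and 160 °C (alternatively about 12 kbar at 25 °C followed by warming) are planned for this donor-substituted, C-3-branched member. Ring C is closed by an intermolecular [4+2] cycloaddition that forms both new ring bonds (C-6–CH2 and C-3–C(OMe)2) on the pyrone frame, after which the lactone bridge leaves as CO2. No stereocentre is created in the product because both bridgeheads of 17 become sp2, and the existing C-1 centre carries no acidic hydrogen and should be untouched under neutral thermal conditions. The regiochemistry follows from the polarisation of both partners and puts the new methoxy group ortho to C-1. Reaction at the pyrone, not the styryl alkene, is expected because only the ring diene is held s-cis and its adduct is drained irreversibly by CO2 loss, while the styryl terminus is deactivated by its para-silyloxyphenyl donor.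

**Step 9**
Reactants: 19 bis-silyl ether from step 8
Product: 20 4-[(E)-2-{4-[(1S)-3-(4-hydroxy-2-methoxyphenyl)-1-(4-methoxyphenyl)propyl]-3,5-dimethoxyphenyl}ethenyl]phenol (target)
Conditions: Bu4NF (2.5 equiv), AcOH (2.5 equiv), THF, 0 °C
Reagents that add atoms: none
Why: Fluoride-mediated cleavage of both aryl silyl ethers, buffered with acetic acid, should free the two phenols without touching the methyl ethers, the E-stilbene or the C-1 centre.

**Compound list**

1 | 4-hydroxy-6-methyl-2H-pyran-2-one | Cc1cc(O)cc(=O)o1 | starting material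
2 | (E)-4-methoxycinnamaldehyde | COc1ccc(/C=C/C=O)cc1 | starting material
3 | (3S)-3-(4-hydroxy-6-methyl-2-oxo-2H-pyran-3-yl)-3-(4-methoxyphenyl)propanal | Cc1cc(O)c([C@@H](CC=O)c2ccc(OC)cc2)c(=O)o1 | intermediate
4 | (4S)-2-hydroxy-4-(4-methoxyphenyl)-7-methyl-3,4-dihydro-2H,5H-pyrano[4,3-b]pyran-5-one (both anomers) | Cc1cc2OC(O)C[C@@H](c3ccc(OC)cc3)c2c(=O)o1 | intermediate
5 | 4-bromo-3-methoxyphenol | COc1cc(O)ccc1Br | starting material
6 | (4-bromo-3-methoxyphenoxy)triisopropylsilane | COc1cc(O[Si](C(C)C)(C(C)C)C(C)C)ccc1Br | intermediate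
7 | [2-methoxy-4-(triisopropylsilyloxy)phenyl]magnesium bromide | COc1cc(O[Si](C(C)C)(C(C)C)C(C)C)ccc1[Mg]Br | intermediate
8 | bromomagnesium 3-[(1S)-1-(4-methoxyphenyl)-3-oxopropyl]-6-methyl-2-oxo-2H-pyran-4-olate | Cc1cc(O[Mg]Br)c([C@@H](CC=O)c2ccc(OC)cc2)c(=O)o1 | intermediate
9 | 4-hydroxy-3-{(1S)-3-hydroxy-1-(4-methoxyphenyl)-3-[2-methoxy-4-(triisopropylsilyloxy)phenyl]propyl}-6-methyl-2H-pyran-2-one (both carbinol epimers) | Cc1cc(O)c([C@@H](CC(O)c2ccc(O[Si](C(C)C)(C(C)C)C(C)C)cc2OC)c2ccc(OC)cc2)c(=O)o1 | intermediate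
10 | 4-hydroxy-3-{(1S)-1-(4-methoxyphenyl)-3-[2-methoxy-4-(triisopropylsilyloxy)phenyl]propyl}-6-methyl-2H-pyran-2-one | Cc1cc(O)c([C@@H](CCc2ccc(O[Si](C(C)C)(C(C)C)C(C)C)cc2OC)c2ccc(OC)cc2)c(=O)o1 | intermediate
11 | 4-methoxy-3-{(1S)-1-(4-methoxyphenyl)-3-[2-methoxy-4-(triisopropylsilyloxy)phenyl]propyl}-6-methyl-2H-pyran-2-one | Cc1cc(OC)c([C@@H](CCc2ccc(O[Si](C(C)C)(C(C)C)C(C)C)cc2OC)c2ccc(OC)cc2)c(=O)o1 | intermediate
12 | 4-(tert-butyldimethylsilyloxy)benzaldehyde | CC(C)(C)[Si](C)(C)Oc1ccc(C=O)cc1 | starting material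
13 | 6-{2-[4-(tert-butyldimethylsilyloxy)phenyl]-2-hydroxyethyl}-4-methoxy-3-{(1S)-1-(4-methoxyphenyl)-3-[2-methoxy-4-(triisopropylsilyloxy)phenyl]propyl}-2H-pyran-2-one (both carbinol epimers) | COc1cc(CC(O)c2ccc(O[Si](C)(C)C(C)(C)C)cc2)oc(=O)c1[C@@H](CCc1ccc(O[Si](C(C)C)(C(C)C)C(C)C)cc1OC)c1ccc(OC)cc1 | intermediate
14 | methanesulfonate of 13 at the benzylic hydroxyl group | COc1cc(CC(OS(C)(=O)=O)c2ccc(O[Si](C)(C)C(C)(C)C)cc2)oc(=O)c1[C@@H](CCc1ccc(O[Si](C(C)C)(C(C)C)C(C)C)cc1OC)c1ccc(OC)cc1 | intermediate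
15 | 6-{(E)-2-[4-(tert-butyldimethylsilyloxy)phenyl]ethenyl}-4-methoxy-3-{(1S)-1-(4-methoxyphenyl)-3-[2-methoxy-4-(triisopropylsilyloxy)phenyl]propyl}-2H-pyran-2-one | COc1cc(/C=C/c2ccc(O[Si](C)(C)C(C)(C)C)cc2)oc(=O)c1[C@@H](CCc1ccc(O[Si](C(C)C)(C(C)C)C(C)C)cc1OC)c1ccc(OC)cc1 | intermediate
16 | 1,1-dimethoxyethene | C=C(OC)OC | starting material
17 | 1-{(E)-2-[4-(tert-butyldimethylsilyloxy)phenyl]ethenyl}-5,8,8-trimethoxy-4-{(1S)-1-(4-methoxyphenyl)-3-[2-methoxy-4-(triisopropylsilyloxy)phenyl]propyl}-2-oxabicyclo[2.2.2]oct-5-en-3-one (bridgehead diastereomers) | O=C1OC2(/C=C/c3ccc(O[Si](C)(C)C(C)(C)C)cc3)CC(OC)(OC)C1([C@@H](CCc4ccc(O[Si](C(C)C)(C(C)C)C(C)C)cc4OC)c5ccc(OC)cc5)C(OC)=C2 | intermediate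
18 | 4-{(E)-2-[4-(tert-butyldimethylsilyloxy)phenyl]ethenyl}-2,6,6-trimethoxy-1-{(1S)-1-(4-methoxyphenyl)-3-[2-methoxy-4-(triisopropylsilyloxy)phenyl]propyl}cyclohexa-1,3-diene | COC1=C([C@@H](CCc2ccc(O[Si](C(C)C)(C(C)C)C(C)C)cc2OC)c2ccc(OC)cc2)C(OC)(OC)CC(/C=C/c2ccc(O[Si](C)(C)C(C)(C)C)cc2)=C1 | intermediate
19 | tert-butyl{4-[(E)-2-(3,5-dimethoxy-4-{(1S)-1-(4-methoxyphenyl)-3-[2-methoxy-4-(triisopropylsilyloxy)phenyl]propyl}phenyl)ethenyl]phenoxy}dimethylsilane | COc1cc(/C=C/c2ccc(O[Si](C)(C)C(C)(C)C)cc2)cc(OC)c1[C@@H](CCc1ccc(O[Si](C(C)C)(C(C)C)C(C)C)cc1OC)c1ccc(OC)cc1 | intermediate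
20 | 4-[(E)-2-{4-[(1S)-3-(4-hydroxy-2-methoxyphenyl)-1-(4-methoxyphenyl)propyl]-3,5-dimethoxyphenyl}ethenyl]phenol | COc1ccc([C@H](CCc2ccc(O)cc2OC)c2c(OC)cc(/C=C/c3ccc(O)cc3)cc2OC)cc1 | target

**Step count**

Total: 9 steps. Longest linear sequence: 8 steps (steps 1, 3, 4, 5, 6, 7, 8, 9, from compounds 1 and 2).

**Steps most likely to fail**

Step 8. The cycloaddition may not start, because the 4-methoxy donor raises the diene LUMO and the branched C-3 substituent crowds the forming C-3–C bond, while the ketene acetal is consumed by oligomerisation or by addition at the styryl terminus. The fallback does not build ring C but takes it from a 3,5-dimethoxystilbene and sets C-1 by a rhodium-catalysed conjugate addition; it sets out from aldehyde 12 and comes back at 19. Horner–Wadsworth–Emmons reaction of 12 with diethyl (3,5-dimethoxybenzyl)phosphonate (NaH, THF) should give tert-butyl{4-[(E)-2-(3,5-dimethoxyphenyl)ethenyl]phenoxy}dimethylsilane F1. Lithiation between the two methoxy groups (n-BuLi, THF, 0 °C) and quenching with DMF should give 4-{(E)-2-[4-(tert-butyldimethylsilyloxy)phenyl]ethenyl}-2,6-dimethoxybenzaldehyde F2. Wittig reaction with Ph3P=CHCHO (PhMe, 80 °C) should give (E)-3-(4-{(E)-2-[4-(tert-butyldimethylsilyloxy)phenyl]ethenyl}-2,6-dimethoxyphenyl)prop-2-enal F3. Asymmetric 1,4-addition of 4-methoxyphenylboronic acid ([RhCl(C2H4)2]2, chiral 2,5-diphenylbicyclo[2.2.2]octa-2,5-diene ligand of the enantiomer that delivers the (S)-product, K3PO4, dioxane/H2O, 40 °C) should give (3S)-3-(4-{(E)-2-[4-(tert-butyldimethylsilyloxy)phenyl]ethenyl}-2,6-dimethoxyphenyl)-3-(4-methoxyphenyl)propanal F4. Addition of Grignard reagent 7 (THF, 0 °C) should give (3S)-3-(4-{(E)-2-[4-(tert-butyldimethylsilyloxy)phenyl]ethenyl}-2,6-dimethoxyphenyl)-3-(4-methoxyphenyl)-1-[2-methoxy-4-(triisopropylsilyloxy)phenyl]propan-1-ol F5, and ionic deoxygenation (Et3SiH, BF3·OEt2, CH2Cl2, −78 °C) should give 19.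

Step 4. The benzylic cation may be diverted instead of reduced: reversible heterolysis of the C-1–pyrone bond in acid would erode the enantiomeric purity, the cation may alkylate a second electron-rich ring B, or the silyl ether may be lost. The fallback replaces the cationic reduction by a radical one (Barton–McCombie deoxygenation); it sets out from 9 and comes back at 11. O-Methylation of 9 under the conditions of step 5 should give 3-{(1S)-3-hydroxy-1-(4-methoxyphenyl)-3-[2-methoxy-4-(triisopropylsilyloxy)phenyl]propyl}-4-methoxy-6-methyl-2H-pyran-2-one F6. Acylation with PhOC(S)Cl (pyridine, DMAP, CH2Cl2) should give O-{(3S)-3-(4-methoxy-6-methyl-2-oxo-2H-pyran-3-yl)-3-(4-methoxyphenyl)-1-[2-methoxy-4-(triisopropylsilyloxy)phenyl]propyl} O-phenyl thiocarbonate F7. Reduction with Bu3SnH and AIBN (PhMe, 90 °C) should give 11.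

Step 3. The Grignard reagent may act mainly as a base (deprotonation of the hydroxyl groups, enolisation of the aldehyde), or the magnesium pyronolate may precipitate, so that the C–C bond formation stalls. The fallback joins ring B without an organomagnesium reagent and without a carbinol, by reductive coupling of a tosylhydrazone with an arylboronic acid. Because a free 4-hydroxypyrone would trap the diazoalkane formed in that coupling as a cyclic ether, the pyrone oxygen is methylated first. The fallback sets out from lactol 4 and bromide 6 and comes back at 11, so that steps 4 and 5 are not needed. Treatment of 4 with Me2SO4 and K2CO3 (MeCN, 25 °C), under which the hemiacetal opens and the freed pyrone oxygen is methylated, should give (3S)-3-(4-methoxy-6-methyl-2-oxo-2H-pyran-3-yl)-3-(4-methoxyphenyl)propanal F8. Condensation with TsNHNH2 (MeOH, 25 °C) should give N'-[(3S)-3-(4-methoxy-6-methyl-2-oxo-2H-pyran-3-yl)-3-(4-methoxyphenyl)propylidene]-4-methylbenzenesulfonohydrazide F9. Bromine–lithium exchange on 6 (n-BuLi, THF, −78 °C), borylation with B(OiPr)3 and aqueous NH4Cl work-up should give [2-methoxy-4-(triisopropylsilyloxy)phenyl]boronic acid F10. Heating F9 with F10 and K2CO3 in dioxane (110 °C) should give 11 with loss of dinitrogen and sulfinate.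

**Further compounds**

F1 | step 8 | tert-butyl{4-[(E)-2-(3,5-dimethoxyphenyl)ethenyl]phenoxy}dimethylsilane | COc1cc(OC)cc(/C=C/c2ccc(O[Si](C)(C)C(C)(C)C)cc2)c1
F2 | step 8 | 4-{(E)-2-[4-(tert-butyldimethylsilyloxy)phenyl]ethenyl}-2,6-dimethoxybenzaldehyde | COc1cc(/C=C/c2ccc(O[Si](C)(C)C(C)(C)C)cc2)cc(OC)c1C=O
F3 | step 8 | (E)-3-(4-{(E)-2-[4-(tert-butyldimethylsilyloxy)phenyl]ethenyl}-2,6-dimethoxyphenyl)prop-2-enal | COc1cc(/C=C/c2ccc(O[Si](C)(C)C(C)(C)C)cc2)cc(OC)c1/C=C/C=O
F4 | step 8 | (3S)-3-(4-{(E)-2-[4-(tert-butyldimethylsilyloxy)phenyl]ethenyl}-2,6-dimethoxyphenyl)-3-(4-methoxyphenyl)propanal | COc1cc(/C=C/c2ccc(O[Si](C)(C)C(C)(C)C)cc2)cc(OC)c1[C@@H](CC=O)c1ccc(OC)cc1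
F5 | step 8 | (3S)-3-(4-{(E)-2-[4-(tert-butyldimethylsilyloxy)phenyl]ethenyl}-2,6-dimethoxyphenyl)-3-(4-methoxyphenyl)-1-[2-methoxy-4-(triisopropylsilyloxy)phenyl]propan-1-ol (both carbinol epimers) | COc1cc(/C=C/c2ccc(O[Si](C)(C)C(C)(C)C)cc2)cc(OC)c1[C@@H](CC(O)c1ccc(O[Si](C(C)C)(C(C)C)C(C)C)cc1OC)c1ccc(OC)cc1
F6 | step 4 | 3-{(1S)-3-hydroxy-1-(4-methoxyphenyl)-3-[2-methoxy-4-(triisopropylsilyloxy)phenyl]propyl}-4-methoxy-6-methyl-2H-pyran-2-one (both carbinol epimers) | Cc1cc(OC)c([C@@H](CC(O)c2ccc(O[Si](C(C)C)(C(C)C)C(C)C)cc2OC)c2ccc(OC)cc2)c(=O)o1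
F7 | step 4 | O-{(3S)-3-(4-methoxy-6-methyl-2-oxo-2H-pyran-3-yl)-3-(4-methoxyphenyl)-1-[2-methoxy-4-(triisopropylsilyloxy)phenyl]propyl} O-phenyl thiocarbonate | Cc1cc(OC)c([C@@H](CC(OC(=S)Oc2ccccc2)c2ccc(O[Si](C(C)C)(C(C)C)C(C)C)cc2OC)c2ccc(OC)cc2)c(=O)o1
F8 | step 3 | (3S)-3-(4-methoxy-6-methyl-2-oxo-2H-pyran-3-yl)-3-(4-methoxyphenyl)propanal | Cc1cc(OC)c([C@@H](CC=O)c2ccc(OC)cc2)c(=O)o1
F9 | step 3 | N'-[(3S)-3-(4-methoxy-6-methyl-2-oxo-2H-pyran-3-yl)-3-(4-methoxyphenyl)propylidene]-4-methylbenzenesulfonohydrazide | Cc1cc(OC)c([C@@H](CC=NNS(=O)(=O)c2ccc(C)cc2)c2ccc(OC)cc2)c(=O)o1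
F10 | step 3 | [2-methoxy-4-(triisopropylsilyloxy)phenyl]boronic acid | COc1cc(O[Si](C(C)C)(C(C)C)C(C)C)ccc1B(O)O
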